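**Plan**
- Retrosynthesis: cut C13=C16 (Wittig) and C12–C13 (thioester + alkylzinc), which frees the C13–C15 unit as (R)-isopropylideneglycerate; then cut C4–CH3 and restore oxygen at C3, giving a bicyclic β-keto ester.
- Key cut: C9–C10 is opened and C4 is re-bonded to C10. This works because C10, the methyl-bearing quaternary carbon of ring A, is 1,3 to the ester carbon C4 through C5; a C4–C10 bond therefore gives a 1,1-diacylcyclopropane whose tertiary carbon is exactly where C9 must attack.
- Forward: two Johnson–Claisen rearrangements build the chain; then β-keto ester, diazo ester, bicyclo[3.1.0]hexanone (five-membered ring C3, C2, C1, C10, C4). One Lewis-acid step then enlarges that ring to six-membered ring A and closes ring B (6-endo) with the 8(17)-olefin in place.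
- Finish: C3 deoxygenation, C4 methylation, then the side chain.
- Stereochemistry: C5/C10 from Cu–bis(oxazoline) cyclopropanation of the E-olefin; C9 from the chair closure; C4 from equatorial methylation of the exocyclic ester enolate (axial CO2Me); C14 from methyl (R)-isopropylideneglycerate.

Key step: step 9

Remark: atoms are numbered as in labdanes (C1–C20). C4 of 18 is enolisable and stays undefined until step 12. Compounds 1, 2, 5, 9, 13 and 25 are taken as catalogue compounds.

Step 1
Reactants: 1 3-[(tert-butyldimethylsilyl)oxy]propanal; 2 2-bromoallyltrimethylsilane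
Product: 4 rac-5-[(tert-butyldimethylsilyl)oxy]-2-[(trimethylsilyl)methyl]pent-1-en-3-ol, via vinyl Grignard reagent 3 (not isolated)
Conditions: Mg, THF, rt; then 1, −78 → 0 °C; aq. NH4Cl
Reagents that add atoms: none
Why: Grignard addition of the 2-metallated allylsilane to the aldehyde; the racemic carbinol centre is erased in step 2.

Step 2
Reactants: 4 rac-5-[(tert-butyldimethylsilyl)oxy]-2-[(trimethylsilyl)methyl]pent-1-en-3-ol; 5 trimethyl orthoacetate
Product: 7 methyl (4Z)-7-[(tert-butyldimethylsilyl)oxy]-4-[(trimethylsilyl)methyl]hept-4-enoate, via mixed ketene acetal 6 (not isolated)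
Conditions: MeC(OMe)3 (excess), EtCO2H (cat.), toluene, 110 °C, MeOH distilled off
Reagents that add atoms: trimethyl orthoacetate (5), CC(OC)(OC)OC
Why: Johnson–Claisen rearrangement through a chair with the CH2CH2OTBS group equatorial should place the two chain arms trans on the trisubstituted olefin (formally Z, since CH2SiMe3 outranks the chain), the geometry that later puts the C9 side chain equatorial; the weak acid catalyst should leave the allylsilane intact.

Step 3
Reactants: 7 methyl (4Z)-7-[(tert-butyldimethylsilyl)oxy]-4-[(trimethylsilyl)methyl]hept-4-enoate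
Product: 8 (4Z)-7-[(tert-butyldimethylsilyl)oxy]-4-[(trimethylsilyl)methyl]hept-4-enal
Conditions: DIBAL-H (1.05 equiv), CH2Cl2, −78 °C; Rochelle salt
Reagents that add atoms: none
Why: DIBAL-H reduction of a methyl ester at −78 °C stops at the aldehyde because the tetrahedral aluminate survives until work-up.

Step 4
Reactants: 8 (4Z)-7-[(tert-butyldimethylsilyl)oxy]-4-[(trimethylsilyl)methyl]hept-4-enal; 9 isopropenylmagnesium bromide
Product: 10 rac-(6Z)-9-[(tert-butyldimethylsilyl)oxy]-2-methyl-6-[(trimethylsilyl)methyl]nona-1,6-dien-3-ol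
Conditions: THF, −78 → 0 °C; aq. NH4Cl
Reagents that add atoms: isopropenylmagnesium bromide (9), C=C(C)[Mg]Br
Why: Grignard addition to the aldehyde gives the 2-methylallylic alcohol needed for the second Claisen step; the racemic carbinol centre is erased in step 5.

Step 5
Reactants: 10 rac-(6Z)-9-[(tert-butyldimethylsilyl)oxy]-2-methyl-6-[(trimethylsilyl)methyl]nona-1,6-dien-3-ol; 5 trimethyl orthoacetate
Product: 12 methyl (4E,8Z)-11-[(tert-butyldimethylsilyl)oxy]-4-methyl-8-[(trimethylsilyl)methyl]undeca-4,8-dienoate, via mixed ketene acetal 11 (not isolated)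
Conditions: MeC(OMe)3 (excess), EtCO2H (cat.), toluene, 110 °C, MeOH distilled off
Reagents that add atoms: trimethyl orthoacetate (5), CC(OC)(OC)OC
Why: A second Johnson–Claisen rearrangement through the chair with the chain equatorial should give the E C5=C10 olefin, whose geometry fixes the relative configuration of C5 and C10 in the cyclopropane.

Step 6
Reactants: 12 methyl (4E,8Z)-11-[(tert-butyldimethylsilyl)oxy]-4-methyl-8-[(trimethylsilyl)methyl]undeca-4,8-dienoate; 13 methyl acetate
Product: 15 methyl (6E,10Z)-13-[(tert-butyldimethylsilyl)oxy]-6-methyl-3-oxo-10-[(trimethylsilyl)methyl]trideca-6,10-dienoate, via lithium enolate of methyl acetate 14 (not isolated)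
Conditions: LDA (3.3 equiv), MeOAc (3.3 equiv), THF, −78 °C; then 12, −78 → 0 °C; 1 M HCl
Reagents that add atoms: methyl acetate (13), COC(C)=O
Why: Crossed Claisen condensation of the ester with excess lithio methyl acetate, driven by deprotonation of the β-keto ester as it forms.

Step 7
Reactants: 15 methyl (6E,10Z)-13-[(tert-butyldimethylsilyl)oxy]-6-methyl-3-oxo-10-[(trimethylsilyl)methyl]trideca-6,10-dienoate
Product: 16 methyl (6E,10Z)-2-diazo-13-[(tert-butyldimethylsilyl)oxy]-6-methyl-3-oxo-10-[(trimethylsilyl)methyl]trideca-6,10-dienoate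
Conditions: p-ABSA, Et3N, MeCN, 0 °C → rt
Reagents that add atoms: 4-acetamidobenzenesulfonyl azide (p-ABSA), CC(=O)Nc1ccc(cc1)S(=O)(=O)N=[N+]=[N-]
Why: Regitz diazo transfer to the active methylene of a β-keto ester under mild base, which the silyl groups and olefins tolerate.

Step 8
Reactants: 16 methyl (6E,10Z)-2-diazo-13-[(tert-butyldimethylsilyl)oxy]-6-methyl-3-oxo-10-[(trimethylsilyl)methyl]trideca-6,10-dienoate
Product: 17 methyl (1R,5R,6R)-6-{(3Z)-6-[(tert-butyldimethylsilyl)oxy]-3-[(trimethylsilyl)methyl]hex-3-en-1-yl}-5-methyl-2-oxobicyclo[3.1.0]hexane-1-carboxylate (C6 chain cis to the C5 methyl)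
Conditions: [Cu(MeCN)4]PF6 (5 mol%), t-Bu-BOX (6 mol%; the ligand enantiomer that gives 17), CH2Cl2, 40 °C, slow addition of 16
Reagents that add atoms: none
Why: Cu(I)–bis(oxazoline) carbenoid intramolecular cyclopropanation of a 2-diazo-3-oxohept-6-enoate closes the five-membered ring onto the proximal olefin stereospecifically (E-olefin gives chain cis to methyl), and the ligand sets the absolute configuration of C5 and C10; any enantiomeric impurity becomes a separable diastereomer after step 16.

Step 9
Reactants: 17 methyl (1R,5R,6R)-6-{(3Z)-6-[(tert-butyldimethylsilyl)oxy]-3-[(trimethylsilyl)methyl]hex-3-en-1-yl}-5-methyl-2-oxobicyclo[3.1.0]hexane-1-carboxylate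
Product: 18 methyl 12-[(tert-butyldimethylsilyl)oxy]-3-oxo-13,14,15,16,18-pentanorlabd-8(17)-en-19-oate (trans-decalin, 5α-H, 9α-H, 10β-CH3; C4 epimers and enol)
Conditions: SnCl4 (1.1 equiv), 2,6-di-tert-butyl-4-methylpyridine (0.2 equiv), CH2Cl2, −78 → −40 °C; aq. NaHCO3
Reagents that add atoms: none
Why: Proposed new method: SnCl4 chelation of the β-keto ester polarises the doubly activated cyclopropane so that the C4–C10 bond ionises toward the tertiary carbon while allylsilane carbon C9 attacks C10 from the rear, and the β-silyl cation at C8 loses Me3Si+ to chloride, leaving the tin enolate of the ring-expanded β-keto ester. The closest known reaction types are Lewis-acid opening of acyl- and 1,1-diacylcyclopropanes with olefin or allylsilane participation (cyclopropyl-ketone-initiated cation–olefin cyclisation) and allylsilane-terminated polyene cyclisation; new is their combination at the internal bond of a bicyclo[3.1.0]hexanone. Ring A is not closed but grows from the five-membered ring (C3, C2, C1, C10, C4) to the six-membered ring as the shared cyclopropane bond breaks and C5 enters the ring, and ring B closes 6-endo-trig at the allylsilane (exo to the breaking C–C bond) through a chair. C10 is set by inversion at the cyclopropane carbon, which with the retained C5 gives the trans ring fusion, and C9 is set by the chair in which the CH2CH2OTBS arm, trans to C7 on the olefin, sits equatorial; C4 stays enolisable until step 12. The step needs cleavage of the internal and not the external cyclopropane bond, secured by the methyl-bearing tertiary C10 against the secondary C5, and an exocyclic C8=C17 olefin, secured by the β-silicon effect. Closure of enolate carbon C4 onto C8 is excluded because the two are anti across the trans C5–C10 bond, and the hindered pyridine suppresses protodesilylation.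

Step 10
Reactants: 18 methyl 12-[(tert-butyldimethylsilyl)oxy]-3-oxo-13,14,15,16,18-pentanorlabd-8(17)-en-19-oate
Product: 19 methyl 12-[(tert-butyldimethylsilyl)oxy]-3-{[(trifluoromethyl)sulfonyl]oxy}-13,14,15,16,18-pentanorlabda-3,8(17)-dien-19-oate
Conditions: NaH, THF, 0 °C; then PhNTf2, 0 °C → rt; aq. NH4Cl
Reagents that add atoms: N-phenylbis(trifluoromethanesulfonimide), O=S(=O)(N(c1ccccc1)S(=O)(=O)C(F)(F)F)C(F)(F)F
Why: O-Sulfonylation of the sodium enolate of the β-keto ester gives the enol triflate, C4 being the only acidic site.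

Step 11
Reactants: 19 methyl 12-[(tert-butyldimethylsilyl)oxy]-3-{[(trifluoromethyl)sulfonyl]oxy}-13,14,15,16,18-pentanorlabda-3,8(17)-dien-19-oate
Product: 20 methyl 12-[(tert-butyldimethylsilyl)oxy]-13,14,15,16,18-pentanorlabda-3,8(17)-dien-19-oate
Conditions: Pd(OAc)2 (5 mol%), PPh3 (10 mol%), HCO2H, Et3N, DMF, 60 °C
Reagents that add atoms: none
Why: Pd-catalysed formate reduction of a vinyl triflate (Cacchi-type hydrogenolysis) removes the C3 oxygen and leaves the Δ3 unsaturated ester; the 1,1-disubstituted olefin should not react.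

Step 12
Reactants: 20 methyl 12-[(tert-butyldimethylsilyl)oxy]-13,14,15,16,18-pentanorlabda-3,8(17)-dien-19-oate
Product: 22 methyl (4S,5R,9S,10R)-12-[(tert-butyldimethylsilyl)oxy]-13,14,15,16-tetranorlabd-8(17)-en-19-oate, via lithium ester enolate 21 (not isolated)
Conditions: Li (2.2 equiv), NH3(l)/THF, −78 °C; then MeI (excess), −78 → −33 °C; NH4Cl
Reagents that add atoms: iodomethane, CI
Why: Birch-type reductive alkylation of an α,β-unsaturated ester: two-electron reduction with protonation at C3 gives the exocyclic ester enolate regiospecifically, and methyl iodide should enter from the equatorial α face, away from the axial C10 methyl, so that the ester ends up axial (4S).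

Step 13
Reactants: 22 methyl (4S,5R,9S,10R)-12-[(tert-butyldimethylsilyl)oxy]-13,14,15,16-tetranorlabd-8(17)-en-19-oate
Product: 23 methyl (4S,5R,9S,10R)-12-hydroxy-13,14,15,16-tetranorlabd-8(17)-en-19-oate
Conditions: TBAF, THF, 0 °C → rt
Reagents that add atoms: none
Why: Fluoride cleavage of the primary silyl ether; the hindered axial ester is untouched.

Step 14
Reactants: 23 methyl (4S,5R,9S,10R)-12-hydroxy-13,14,15,16-tetranorlabd-8(17)-en-19-oate
Product: 24 methyl (4S,5R,9S,10R)-12-iodo-13,14,15,16-tetranorlabd-8(17)-en-19-oate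
Conditions: I2, PPh3, imidazole, CH2Cl2, 0 °C → rt
Reagents that add atoms: iodine, II
Why: Appel-type iodination of an unhindered primary alcohol via the alkoxyphosphonium ion.

Step 15
Reactants: 25 methyl (R)-2,2-dimethyl-1,3-dioxolane-4-carboxylate
Product: 26 S-ethyl (R)-2,2-dimethyl-1,3-dioxolane-4-carbothioate
Conditions: AlMe3, EtSH, CH2Cl2, 0 °C → rt
Reagents that add atoms: ethanethiol, CCS
Why: The aluminium thiolate formed from AlMe3 and EtSH converts a methyl ester into the S-ethyl thioester without touching the acetonide or the α stereocentre.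

Step 16
Reactants: 24 methyl (4S,5R,9S,10R)-12-iodo-13,14,15,16-tetranorlabd-8(17)-en-19-oate; 26 S-ethyl (R)-2,2-dimethyl-1,3-dioxolane-4-carbothioate
Product: 28 methyl (14R)-14,15-(isopropylidenedioxy)-13-oxo-16-norlabd-8(17)-en-19-oate, via alkylzinc iodide 27 (not isolated)
Conditions: Zn dust (activated with BrCH2CH2Br, TMSCl), DMA, 40 °C; then 26, PdCl2(PPh3)2 (5 mol%), toluene, rt
Reagents that add atoms: none
Why: Zinc insertion into the primary iodide gives an organozinc that tolerates the ester, and Fukuyama coupling (Pd-catalysed acylation by the thioester) forms C12–C13 without epimerising the α-alkoxy ketone.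

Step 17
Reactants: 28 methyl (14R)-14,15-(isopropylidenedioxy)-13-oxo-16-norlabd-8(17)-en-19-oate
Product: 29 methyl (14S)-14,15-(isopropylidenedioxy)labda-8(17),13(16)-dien-19-oate
Conditions: Ph3PCH3Br, KHMDS, THF, 0 °C; then 28, −78 → 0 °C
Reagents that add atoms: methyltriphenylphosphonium bromide, C[P+](c1ccccc1)(c1ccccc1)c1ccccc1.[Br-]
Why: Wittig methylenation of the unhindered ketone at low temperature; the neopentyl-type methyl ester is inert and C14 should keep its configuration because carbonyl addition outruns enolisation (the descriptor changes from R to S only through the priority switch).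

Step 18
Reactants: 29 methyl (14S)-14,15-(isopropylidenedioxy)labda-8(17),13(16)-dien-19-oate
Product: 30 methyl (14S)-14,15-dihydroxylabda-8(17),13(16)-dien-19-oate (CNP0185041.1)
Conditions: AcOH/H2O/THF (3:1:1), 40 °C
Reagents that add atoms: none
Why: Mild acid hydrolysis of the isopropylidene acetal releases the 14,15-diol and should leave both 1,1-disubstituted olefins in place.

**Compound list**
1 | 3-[(tert-butyldimethylsilyl)oxy]propanal | O=CCCO[Si](C)(C)C(C)(C)C | starting material
2 | 2-bromoallyltrimethylsilane | C=C(Br)C[Si](C)(C)C | starting material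
3 | [3-(trimethylsilyl)prop-1-en-2-yl]magnesium bromide | C=C([Mg]Br)C[Si](C)(C)C | intermediate (not isolated)
4 | rac-5-[(tert-butyldimethylsilyl)oxy]-2-[(trimethylsilyl)methyl]pent-1-en-3-ol | C=C(C[Si](C)(C)C)C(O)CCO[Si](C)(C)C(C)(C)C | intermediate
5 | trimethyl orthoacetate | CC(OC)(OC)OC | starting material
6 | mixed ketene acetal of 4 (1-methoxyvinyl ether) | C=C(OC)OC(CCO[Si](C)(C)C(C)(C)C)C(=C)C[Si](C)(C)C | intermediate (not isolated)
7 | methyl (4Z)-7-[(tert-butyldimethylsilyl)oxy]-4-[(trimethylsilyl)methyl]hept-4-enoate | COC(=O)CC/C(C[Si](C)(C)C)=C/CCO[Si](C)(C)C(C)(C)C | intermediate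
8 | (4Z)-7-[(tert-butyldimethylsilyl)oxy]-4-[(trimethylsilyl)methyl]hept-4-enal | O=CCC/C(C[Si](C)(C)C)=C/CCO[Si](C)(C)C(C)(C)C | intermediate
9 | isopropenylmagnesium bromide | C=C(C)[Mg]Br | starting material
10 | rac-(6Z)-9-[(tert-butyldimethylsilyl)oxy]-2-methyl-6-[(trimethylsilyl)methyl]nona-1,6-dien-3-ol | C=C(C)C(O)CC/C(C[Si](C)(C)C)=C/CCO[Si](C)(C)C(C)(C)C | intermediate
11 | mixed ketene acetal of 10 (1-methoxyvinyl ether) | C=C(OC)OC(CC/C(C[Si](C)(C)C)=C/CCO[Si](C)(C)C(C)(C)C)C(C)=C | intermediate (not isolated)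
12 | methyl (4E,8Z)-11-[(tert-butyldimethylsilyl)oxy]-4-methyl-8-[(trimethylsilyl)methyl]undeca-4,8-dienoate | COC(=O)CC/C(C)=C/CC/C(C[Si](C)(C)C)=C/CCO[Si](C)(C)C(C)(C)C | intermediate
13 | methyl acetate | COC(C)=O | starting material
14 | lithium enolate of methyl acetate | C=C(OC)O[Li] | intermediate (not isolated)
15 | methyl (6E,10Z)-13-[(tert-butyldimethylsilyl)oxy]-6-methyl-3-oxo-10-[(trimethylsilyl)methyl]trideca-6,10-dienoate | COC(=O)CC(=O)CC/C(C)=C/CC/C(C[Si](C)(C)C)=C/CCO[Si](C)(C)C(C)(C)C | intermediate
16 | methyl (6E,10Z)-2-diazo-13-[(tert-butyldimethylsilyl)oxy]-6-methyl-3-oxo-10-[(trimethylsilyl)methyl]trideca-6,10-dienoate | COC(=O)C(=[N+]=[N-])C(=O)CC/C(C)=C/CC/C(C[Si](C)(C)C)=C/CCO[Si](C)(C)C(C)(C)C | intermediate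
17 | methyl (1R,5R,6R)-6-{(3Z)-6-[(tert-butyldimethylsilyl)oxy]-3-[(trimethylsilyl)methyl]hex-3-en-1-yl}-5-methyl-2-oxobicyclo[3.1.0]hexane-1-carboxylate | COC(=O)[C@@]12C(=O)CC[C@]1(C)[C@H]2CC/C(C[Si](C)(C)C)=C/CCO[Si](C)(C)C(C)(C)C | intermediate
18 | methyl 12-[(tert-butyldimethylsilyl)oxy]-3-oxo-13,14,15,16,18-pentanorlabd-8(17)-en-19-oate (C4 epimers/enol) | CC(C)(C)[Si](C)(C)OCC[C@H]1C(=C)CC[C@@H]2[C@]1(C)CCC(=O)C2C(=O)OC | intermediate
19 | methyl 12-[(tert-butyldimethylsilyl)oxy]-3-{[(trifluoromethyl)sulfonyl]oxy}-13,14,15,16,18-pentanorlabda-3,8(17)-dien-19-oate | CC(C)(C)[Si](C)(C)OCC[C@H]1C(=C)CC[C@@H]2[C@]1(C)CCC(OS(=O)(=O)C(F)(F)F)=C2C(=O)OC | intermediate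
20 | methyl 12-[(tert-butyldimethylsilyl)oxy]-13,14,15,16,18-pentanorlabda-3,8(17)-dien-19-oate | CC(C)(C)[Si](C)(C)OCC[C@H]1C(=C)CC[C@@H]2[C@]1(C)CCC=C2C(=O)OC | intermediate
21 | lithium enolate (ketene acetal) of methyl 12-[(tert-butyldimethylsilyl)oxy]-13,14,15,16,18-pentanorlabd-8(17)-en-19-oate | CC(C)(C)[Si](C)(C)OCC[C@H]1C(=C)CC[C@@H]2[C@]1(C)CCCC2=C(OC)O[Li] | intermediate (not isolated)
22 | methyl (4S,5R,9S,10R)-12-[(tert-butyldimethylsilyl)oxy]-13,14,15,16-tetranorlabd-8(17)-en-19-oate | CC(C)(C)[Si](C)(C)OCC[C@H]1C(=C)CC[C@@H]2[C@]1(C)CCC[C@]2(C)C(=O)OC | intermediate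
23 | methyl (4S,5R,9S,10R)-12-hydroxy-13,14,15,16-tetranorlabd-8(17)-en-19-oate | OCC[C@H]1C(=C)CC[C@@H]2[C@]1(C)CCC[C@]2(C)C(=O)OC | intermediate
24 | methyl (4S,5R,9S,10R)-12-iodo-13,14,15,16-tetranorlabd-8(17)-en-19-oate | ICC[C@H]1C(=C)CC[C@@H]2[C@]1(C)CCC[C@]2(C)C(=O)OC | intermediate
25 | methyl (R)-2,2-dimethyl-1,3-dioxolane-4-carboxylate | COC(=O)[C@H]1COC(C)(C)O1 | starting material
26 | S-ethyl (R)-2,2-dimethyl-1,3-dioxolane-4-carbothioate | CCSC(=O)[C@H]1COC(C)(C)O1 | intermediate
27 | alkylzinc iodide from 24 (12-(iodozincio) ester) | I[Zn]CC[C@H]1C(=C)CC[C@@H]2[C@]1(C)CCC[C@]2(C)C(=O)OC | intermediate (not isolated)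
28 | methyl (14R)-14,15-(isopropylidenedioxy)-13-oxo-16-norlabd-8(17)-en-19-oate | O=C(CC[C@H]1C(=C)CC[C@@H]2[C@]1(C)CCC[C@]2(C)C(=O)OC)[C@H]1COC(C)(C)O1 | intermediate
29 | methyl (14S)-14,15-(isopropylidenedioxy)labda-8(17),13(16)-dien-19-oate | C=C(CC[C@H]1C(=C)CC[C@@H]2[C@]1(C)CCC[C@]2(C)C(=O)OC)[C@H]1COC(C)(C)O1 | intermediate
30 | methyl (4S,5R,9S,10R,14S)-14,15-dihydroxylabda-8(17),13(16)-dien-19-oate (CNP0185041.1) | C=C(CC[C@H]1C(=C)CC[C@@H]2[C@]1(C)CCC[C@]2(C)C(=O)OC)[C@H](O)CO | target

**Step count:** 18 steps in total. The longest linear sequence is 17 steps (steps 1–14, then 16–18); step 15 is a one-step side branch.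

**Steps most likely to fail**

Step 9 (key step, proposed new method). The olefin may fail to take part in the ionisation, so that the C10 cation is captured by chloride or lost by proton elimination. The external cyclopropane bond may break instead of the internal one, or the allylsilane may be protodesilylated before it cyclises. The fallback separates ring expansion from ring B closure, using two operations of known type; it sets out from 17 and comes back at 18. Opening of the diacylcyclopropane 17 with anhydrous MgI2 (CH2Cl2/Et2O, 0 °C), a Lewis acid that brings its own nucleophile, should deliver iodide to the tertiary carbon. This gives the ring-expanded methyl 5-iodo-5-methyl-2-oxo-6-{(3Z)-6-[(tert-butyldimethylsilyl)oxy]-3-[(trimethylsilyl)methyl]hex-3-en-1-yl}cyclohexane-1-carboxylate F1. Ionisation of this tertiary iodide with AgOTf and 2,6-di-tert-butylpyridine (CH2Cl2, −78 °C) then generates the C10 cation in a preformed six-membered ring. The allylsilane closes ring B as in a conventional cation–olefin cyclisation to give 18.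

Step 8. Enantio-induction by the copper carbenoid may be poor on the trisubstituted olefin, and competing allylic C–H insertion may erode the yield. The fallback replaces asymmetric induction by resolution; it sets out from 16 and comes back at 17. Cyclopropanation of 16 with achiral Rh2(OAc)4 (CH2Cl2, rt) should give 17 together with its mirror image, methyl (1S,5S,6S)-6-{(3Z)-6-[(tert-butyldimethylsilyl)oxy]-3-[(trimethylsilyl)methyl]hex-3-en-1-yl}-5-methyl-2-oxobicyclo[3.1.0]hexane-1-carboxylate F2. The racemate is separated by preparative chromatography on a chiral stationary phase and 17 continues in step 9.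

Step 12. The dissolving metal may over-reduce the ester, the enolate may be lost by proton transfer before it is alkylated, or methylation may show poor facial selectivity. The fallback separates reduction from alkylation; it sets out from 20 and comes back at 22. Conjugate reduction of 20 with Mg in MeOH (rt) should give the saturated ester, methyl 12-[(tert-butyldimethylsilyl)oxy]-13,14,15,16,18-pentanorlabd-8(17)-en-19-oate F3, as a mixture of C4 epimers. Deprotonation with LDA/HMPA (THF, −78 °C) regenerates enolate 21 under aprotic conditions, and methyl iodide then gives 22 with the same equatorial approach.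

Further compounds
F1 | step 9 | methyl 5-iodo-5-methyl-2-oxo-6-{(3Z)-6-[(tert-butyldimethylsilyl)oxy]-3-[(trimethylsilyl)methyl]hex-3-en-1-yl}cyclohexane-1-carboxylate (C5 of the labdane numbering fixed, iodide-bearing carbon and C4 undefined) | COC(=O)C1C(=O)CCC(C)(I)[C@H]1CC/C(C[Si](C)(C)C)=C/CCO[Si](C)(C)C(C)(C)C
F2 | step 8 | methyl (1S,5S,6S)-6-{(3Z)-6-[(tert-butyldimethylsilyl)oxy]-3-[(trimethylsilyl)methyl]hex-3-en-1-yl}-5-methyl-2-oxobicyclo[3.1.0]hexane-1-carboxylate (enantiomer of 17) | COC(=O)[C@]12C(=O)CC[C@@]1(C)[C@@H]2CC/C(C[Si](C)(C)C)=C/CCO[Si](C)(C)C(C)(C)C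
F3 | step 12 | methyl 12-[(tert-butyldimethylsilyl)oxy]-13,14,15,16,18-pentanorlabd-8(17)-en-19-oate (C4 epimers) | CC(C)(C)[Si](C)(C)OCC[C@H]1C(=C)CC[C@@H]2[C@]1(C)CCCC2C(=O)OC
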